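The data stem from a simulated flask for substances that don't exist; noise was put on by code.

If reagent and catalyst can be frozen at their levels, each portion of substrate ages on its own, and a fed flask is a sum of younger batch flasks.

| flask | substrate | reagent | catalyst | remark | time |
|---|---|---|---|---|---|
| amber | 10 mM | 25 mM | 0.20 mM | run made earlier |  |
| blue | 10 mM | 12 mM | 0.20 mM | run made earlier |  |
| violet | 10 mM | 50 mM | 0.20 mM | run made earlier |  |
| winter | 10 mM | 25.0 mM | 0.20 mM | everything together at the start | 40 h |
| noon | 10 mM | 25.0 mM (fed, over 30 h) | 0.20 mM | all else is in the flask from the start; the feed brings no volume worth counting | 40 h |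
| summer | 10 mM (fed, over 30 h) | 25.0 mM | 0.20 mM | all else is in the flask from the start; the feed brings no volume worth counting | 40 h |

| run | time / h | target / % | substrate / % |
|---|---|---|---|
| amber | 6.00 | 0.4 | 89.3 |
| amber | 12.0 | 1.6 | 81.5 |
| amber | 15.0 | 4.0 | 76.2 |
| amber | 25.0 | 9.9 | 64.3 |
| amber | 30.0 | 11.9 | 58.0 |
| amber | 40.0 | 17.4 | 48.3 |
| blue | 2.50 | 0.5 | 96.7 |
| blue | 8.00 | 0.4 | 86.4 |
| blue | 15.0 | 2.2 | 77.7 |
| blue | 20.0 | 3.4 | 71.5 |
| blue | 30.0 | 7.1 | 58.5 |
| blue | 40.0 | 11.2 | 49.1 |
| blue | 50.0 | 15.1 | 41.7 |
| violet | 4.00 | 0.7 | 93.6 |
| violet | 6.00 | 1.5 | 89.9 |
| violet | 8.00 | 2.6 | 87.5 |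
| violet | 15.0 | 8.2 | 77.0 |
| violet | 20.0 | 11.6 | 69.8 |
| violet | 30.0 | 20.0 | 57.7 |
| violet | 50.0 | 36.7 | 40.1 |

(scatter of a reading: 0.5 percentage points)

- percentages count the substrate that a species holds: one idle adduct counts as two
- target is meant together with its idle adduct
- steps under discussion: substrate + catalyst -> catalyst + intermediate; reagent + catalyst + intermediate <-> catalyst + target; target <-> isomer of the product; substrate + target <-> idle adduct
- in an amount of target, one idle adduct counts as one target

- the best flask by amount of target, in percent of the substrate charged; "all alike" if 1.5 percentage points covers them all (winter / noon / summer / all alike)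
- amount of target at the end, in percent of the substrate charged, winter
- amount of target at the end, in percent of the substrate charged, noon
- amount of target at the end, in percent of the substrate charged, summer

Freezing looks fair: each step that takes up the catalyst gives it back, and the target in the amber run at 40.0 h stands for 6.96% of the reagent charge. With the idle adduct set aside, the steps become pseudo-first-order. Winter has amber's charges, so I expect about amber's reading at its last time, 17.4%. Noon's fed reagent, counted without use, averages 15.6 mM over the time, above the 12 mM of the blue run, which read 11.2% at 40.0 h, so noon should fall between blue and amber.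

Summer is the dispute. The first chemist holds that target follows reacted substrate. Amber's last substrate reading puts its fall at 0.0182 h⁻¹, so a steady feed has reacted 0.692 of what a batch has, which makes 12.0%.

The second chemist, whose reckoning I commit to, holds that target lags behind through the intermediate, so age counts for more. Call 1.50 the age exponent: the power of time by which target grows in amber between 15.0 h and 40.0 h, a reading with its scatter. That span roughly matches summer's portions, aged from 10.0 h to 40 h. Averaging age, as a fraction of the time and raised to that power, over the feed gives summer 0.517 of a batch, so 9.00%.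

The forecast stands nearer the first chemist on summer: winter best, with 17.2%, 15.2% and 11.5% for winter, noon and summer, and its ground for summer is that “substrate arrives late, so less has reacted”.

The flask gives 18.8% in winter, 16.4% in noon and 9.67% in summer, so winter holds more target than either other flask.

    substrate + catalyst → catalyst + intermediate (k = 85.7 M⁻¹ h⁻¹)
    reagent + catalyst + intermediate ⇌ catalyst + target (K = 663 M⁻¹, k = 5120 M⁻² h⁻¹)
    target ⇌ isomer of the product (K = 0.730, k = 0.00169 h⁻¹)
    substrate + target ⇌ idle adduct, settled at all times (K = 34.0 M⁻¹)

Applied to winter's result, the age share gives 9.72% for summer against 9.67%, while the reacted share gives 13.0%. The first chemist's view belongs late: at 400 h, with substrate at 0.247% in winter and 0.308% in summer, target stands at 66.3% and 66.8%. A neighbouring flask is summer with 0.34 mM of catalyst. Both steps on the way to target carry the catalyst, so I stretch each portion's age by 1.70, and the age exponent puts target at 21.4%. That flask gives 20.7%.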